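Add Q and E at any ash reading and the sum stays near the whole charge; at the last reading it is 98.5%. So Q comes from E, and one molecule of E can be followed: at each moment it is either free or sitting as Q.

| setting | ash | larch | flask |
|---|---|---|---|
| E | 0.10 M | 0.15 M | 0.10 M |
| X | 0.20 M | 0.20 M | 0.200 M |
| D | 25 mM (held) | 25 mM (held) | 25 mM (held) |
| temperature | 5 °C | 11 °C | 5 °C |
| remark | the very flask that is asked about, followed so far | run made earlier |  |
| time |  |  | 8.0 d |

ash run (percent of the E charged)

| time / d | Q / % | E / % |
|---|---|---|
| 0.833 | 22.8 | 77.6 |
| 2.50 | 28.2 | 70.5 |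
| 4.00 | 28.5 | 71.8 |
| 6.00 | 28.8 | 69.7 |

larch run (percent of the E charged)

| time / h | Q / % | E / % |
|---|---|---|
| 10.0 | 15.1 | 85.1 |
| 20.0 | 20.2 | 78.0 |
| 30.0 | 21.5 | 76.3 |
| 40.0 | 23.6 | 77.9 |

(each reading ± 1 percentage point)

- summer: change nothing and wait 4.0 d more
- winter: at 8.0 d take out 90% of the Q then present, then wait 4.0 d
- autumn: at 8.0 d add E, 50.0% of the amount charged, then wait 4.0 d
- midnight: at 8.0 d raise the temperature by 25 K, then wait 4.0 d

- at the start none of Z is dissolved
- what is taken out of Q is counted as made
- what may be going on: E + Z <-> Q; X + Z <-> G; D <-> Z; Z -> J; 2 Z -> L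
- additions bring no volume worth counting

* Q, in percent of the E first charged, at 8.0 d
* which option adds most Q ("none" when 2 percentage points or less is all one gets) (summer / winter / autumn / midnight / none)
* Q present, with what was taken out counted in, in percent of the E first charged, after winter
* Q present, with what was taken out counted in, in percent of the E first charged, after autumn

Two people argue over the ash flask. The first says this fork runs both ways, because a molecule that became Q can fall back to E. From the last three ash readings I reckon 28.7% for the holding share, the fraction of E and Q together that stands as Q while Z stays level. On this view, Q at 8.0 d is that share of the charge. Taking out 90% of the Q leaves 74.2% of the charge to divide again, so Q counted comes to 47.1%. Adding 50.0% more E gives 43.0%.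

The second says the fork runs one way: Q, once made, stays, and the flat stretch is merely a slow pace. He points out that Q rose between every larch reading, and that ash Q still gained 0.6 percentage points from 2.50 d to 6.00 d. At that pace, 4.0 d more adds 0.69 points, whatever is taken out, which is less than the margin of 2 points. His answer is none.

The forecast sides with the first: 28.6% at 8.0 d, winter as the best option, 47% after winter and 42.9% after autumn. Its ground: “The plateau is therefore most likely the true equilibrium of E + Z ⇌ Q”. Those figures are its own; mine above stand beside them.

The flask gives 29.3% at 8.0 d, and winter is best: winter adds 19 points, autumn 15 points, summer 0 points and midnight −22 points, with 47.9% counted after winter and 43.9% after autumn. The first view stands, as thermodynamic rather than kinetic control of the step between E and Q: waiting ten times as long changes nothing in Q. The relaxation half-life of E + Z and Q, both ways together and by that step alone, is 0.385 h at 8.00 d, far shorter than the 8.0 d of the run. The rise the second view counted on belongs to the early stretch: before 1.05 d, Q still stood more than 5 points from its value at 8.0 d.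

    E + Z ⇌ Q (K = 19.0 M⁻¹, k = 12.4 M⁻¹ h⁻¹, Ea = 64.0 kJ mol⁻¹, ΔH = −12.0 kJ mol⁻¹)
    X + Z ⇌ G (K = 36.0 M⁻¹, k = 2.62 M⁻¹ h⁻¹, Ea = 70.0 kJ mol⁻¹, ΔH = −61.0 kJ mol⁻¹)
    D ⇌ Z, rate k3*(csat - [Z]) (kL = 0.373 h⁻¹)
    Z → J (k = 0.0400 h⁻¹, Ea = 94.0 kJ mol⁻¹)
    2 Z → L (k = 0.340 M⁻¹ h⁻¹, Ea = 72.0 kJ mol⁻¹)
    (constants at 5 °C)

The neighbour flask with 0.80 M of X has the E charge and temperature of the asked flask, so the holding share, taken with Z at the same level, puts Q at 28.7% at 8.0 d. The computed answer is 29.2%, with Z at 0.0217 M, about the 0.0218 M of the asked flask.

The runs were generated by integration with made-up constants, and the scatter is random.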